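**Plan**
1. Retrosynthesis: remove the sulfate and the O-protecting groups; C4=CH2 ← C4=O; C8–H ← C7=C8. Then cut C5–C6 and C7–C8 of ring B together, so that the C6–C7 unit leaves as a vinylphosphonium salt. Then cut C8–CH3 (thioester), C9–C11 (benzyl bromide) and C9–C10 (conjugate addition to 2-methylcyclohex-2-en-1-one).
2. Enabling feature: in ring B, C6–C7 is the only unsubstituted CH2–CH2 unit. It joins C5, the α-carbon of the ring A carbonyl C4, to C8, a methyl-bearing carbon four atoms away (C5–C10–C9–C8). A C5 enolate and a C8 methyl ketone can therefore be bridged by one two-carbon reagent that is an electrophile at C6 and an ylide at C7.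
3. Forward: arene 8 (steps 1–5); ring A with C10 and C9 (steps 6–9); ring B by the annulation (step 10); C8–H, C4 methylidene, sulfate, deprotection (steps 11–14).
4. Stereochemistry: C10 from an enantioselective Mukaiyama–Michael addition; C9 by 1,2-induction from C10; C5 in the key step, anti to the C9 substituent on C10 (trans ring fusion); C8 by hydrogenation from the face opposite the axial C5 and C9 methyls.

Key step: step 10

Remarks. Locants C1–C11 follow the sesquiterpene numbering of the decalin: C4 the ring carbon that carries the methylidene group, C5 methylated ring-fusion carbon, C8 CH(CH3), C9 quaternary carbon, C10 ring-fusion CH, C11 benzylic CH2. TIPS = tri(propan-2-yl)silyl. Ar1 = 2-(benzyloxy)-3-(TIPS-oxy)-5-[(TIPS-oxy)methyl]phenyl; Ar2 = the same ring with a free 2-OH. A change of descriptor at an untouched centre (C10 in 13 and 15) reflects only a change of priorities. Assumption: the target is drawn as the free hydrogen sulfate; it is set free from its salt by cold proton exchange in the last step and would be stored as a salt.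

**Step 1**
Reactants: 1 3-bromo-4,5-dihydroxybenzaldehyde
Product: 2 4-(benzyloxy)-3-bromo-5-hydroxybenzaldehyde
Conditions: BnBr (1.05 equiv), NaHCO3, NaI (cat.), DMF, 40 °C
Reagents that add atoms: benzyl bromide, BrCc1ccccc1
Why: Williamson ether synthesis; the 4-OH (para to the formyl group, ortho to bromine) is the more acidic phenol and the only one ionised by hydrogen carbonate, so benzylation should be regioselective.

**Step 2**
Reactants: 2 4-(benzyloxy)-3-bromo-5-hydroxybenzaldehyde
Product: 3 [4-(benzyloxy)-3-bromo-5-hydroxyphenyl]methanol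
Conditions: NaBH4, MeOH–THF, 0 °C
Reagents that add atoms: none
Why: Borohydride reduction of the aldehyde; the aryl bromide and the benzyl ether are inert.

**Step 3**
Reactants: 3 [4-(benzyloxy)-3-bromo-5-hydroxyphenyl]methanol
Product: 4 {[4-(benzyloxy)-3-bromo-5-(TIPS-oxy)phenyl]methoxy}tri(propan-2-yl)silane
Conditions: TIPSCl (2.5 equiv), imidazole, DMF, 40 °C
Reagents that add atoms: chlorotri(propan-2-yl)silane, CC(C)[Si](Cl)(C(C)C)C(C)C
Why: Silyl ether formation at the phenol and the primary alcohol; both groups are fluoride-labile and survive bases, organometallic reagents and hydrogenation.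

**Step 4**
Reactants: 4 {[4-(benzyloxy)-3-bromo-5-(TIPS-oxy)phenyl]methoxy}tri(propan-2-yl)silane
Product: 7 {2-(benzyloxy)-3-(TIPS-oxy)-5-[(TIPS-oxy)methyl]phenyl}methanol, via aryllithium 5 (not isolated), via aldehyde 6 (not isolated)
Conditions: n-BuLi, THF, −78 °C; DMF, −78 → 0 °C; then MeOH, NaBH4, 0 °C
Reagents that add atoms: N,N-dimethylformamide, CN(C)C=O
Why: Bromine–lithium exchange, formylation of the aryllithium with DMF and borohydride reduction in one pot; the silyl ether is not ortho to the lithiated carbon, so no silyl migration is expected.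

**Step 5**
Reactants: 7 {2-(benzyloxy)-3-(TIPS-oxy)-5-[(TIPS-oxy)methyl]phenyl}methanol
Product: 8 2-(benzyloxy)-3-(TIPS-oxy)-5-[(TIPS-oxy)methyl]benzyl bromide
Conditions: CBr4, PPh3, 2,6-lutidine, CH2Cl2, 0 °C
Reagents that add atoms: tetrabromomethane, BrC(Br)(Br)Br
Why: Appel bromination of the primary benzylic alcohol under buffered conditions that spare the silyl ethers.

**Step 6**
Reactants: 9 S-ethyl propanethioate
Product: 11 {[1-(ethylsulfanyl)prop-1-en-1-yl]oxy}trimethylsilane, via lithium enolate 10 (not isolated)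
Conditions: LiN(iPr)2, THF, −78 °C; Me3SiCl; distillation
Reagents that add atoms: chlorotrimethylsilane, C[Si](C)(C)Cl
Why: O-silylation of the thioester enolate gives the silyl ketene thioacetal; its E/Z ratio is of no consequence.

**Step 7**
Reactants: 12 2-methylcyclohex-2-en-1-one; 11 {[1-(ethylsulfanyl)prop-1-en-1-yl]oxy}trimethylsilane
Product: 13 S-ethyl (2RS)-2-[(1S)-2-methyl-3-(trimethylsilyloxy)cyclohex-2-en-1-yl]propanethioate
Conditions: (S)-diphenylprolinol-derived B-(2-methylphenyl)oxazaborolidine protonated by HN(SO2CF3)2 (20 mol %), Ph3P=O (25 mol %), toluene, −20 °C; non-aqueous work-up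
Reagents that add atoms: none
Why: Catalytic enantioselective Mukaiyama–Michael addition to the six-membered enone: the cationic chiral oxazaborolidine binds the enone carbonyl and exposes one face of C10 (the catalyst antipode serves if the sense is opposite), silyl transfer to oxygen stores the regiochemistry of the C5 enolate as the enol silane, and the C9 epimer mixture is planarised in step 8.

**Step 8**
Reactants: 13 S-ethyl (2RS)-2-[(1S)-2-methyl-3-(trimethylsilyloxy)cyclohex-2-en-1-yl]propanethioate; 8 2-(benzyloxy)-3-(TIPS-oxy)-5-[(TIPS-oxy)methyl]benzyl bromide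
Product: 15 S-ethyl (2S)-3-(Ar1)-2-methyl-2-[(1R)-2-methyl-3-(trimethylsilyloxy)cyclohex-2-en-1-yl]propanethioate, via lithium enolate 14 (not isolated)
Conditions: LiN(iPr)2, THF–DMPU, −78 °C; then 8, −78 → −40 °C; Et3N-deactivated silica
Reagents that add atoms: none
Why: Enolate alkylation (SN2 at the benzylic bromide): with the C10–H bond eclipsing the enolate double bond (allylic 1,3-strain) the C5 flank with its vinylic methyl shields one face, so 8 should enter from the C1 side and set the quaternary C9 as (2S) by 1,2-induction from C10.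

**Step 9**
Reactants: 15 S-ethyl (2S)-3-(Ar1)-2-methyl-2-[(1R)-2-methyl-3-(trimethylsilyloxy)cyclohex-2-en-1-yl]propanethioate
Product: 16 (3S)-4-(Ar1)-3-methyl-3-[(1R)-2-methyl-3-(trimethylsilyloxy)cyclohex-2-en-1-yl]butan-2-one
Conditions: Me2CuLi (from MeLi and CuI), Et2O, −78 → −20 °C; NH4Cl/NH3 work-up
Reagents that add atoms: lithium dimethylcuprate, [Li+].C[Cu-]C
Why: Thioester-to-ketone substitution with a Gilman cuprate stops at the methyl ketone and leaves the enol silane, the silyl ethers and the quaternary centre untouched.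

**Step 10**
Reactants: 16 (3S)-4-(Ar1)-3-methyl-3-[(1R)-2-methyl-3-(trimethylsilyloxy)cyclohex-2-en-1-yl]butan-2-one; 17 vinyltriphenylphosphonium bromide
Product: 20 (4aS,5S,8aS)-5-[(Ar1)methyl]-5,6,8a-trimethyl-3,4,4a,5,8,8a-hexahydronaphthalen-1(2H)-one, via ammonium enolate 18 (not isolated), via phosphonium ylide 19 (not isolated)
Conditions: Bu4N[Ph3SiF2] (1.05 equiv) added to 16 and 17 (1.5 equiv), MeCN–THF, −40 → 23 °C, then 70 °C
Reagents that add atoms: none
Why: Fluoride removes the trimethylsilyl group of 16 and sets free enolate 18 at C5 only; 18 adds through C5 to the β-carbon of 17 (Michael addition, C5–C6) to give ylide 19, whose carbanionic C7 attacks the C8 methyl ketone and collapses through the oxaphosphetane to the C7=C8 olefin (intramolecular Wittig olefination). The closest known reaction type is the Michael addition/intramolecular Wittig annulation of enolates with vinylphosphonium salts, which turns a carbanion that carries a ketone on the third atom along its chain (here C5–C10–C9–C8=O) into a 1-methylcyclohexene. Ring B is closed in the Wittig event as a six-membered ring by attack of the chain carbanion on an exocyclic carbonyl (6-exo-trig addition), and the ring enforces the cis olefin. The new stereocentre C5 is set in the Michael step: the quaternary C9 group on C10 lies pseudoaxial (allylic strain with the C5 methyl) and the electrophile enters the enolate anti to it, which gives the trans relation of C6 and C9 and hence the trans ring fusion. The step needs C-alkylation at C5 ahead of proton transfer to the enolate, and Wittig closure onto C8 and not C4; the first is secured by generating the enolate regiospecifically in the presence of excess 17, the second by ring size (closure onto C4 would give a four-membered ring), and the ylide is a weaker base than either ketone enolate, so enolisation by it is unfavourable.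

**Step 11**
Reactants: 20 (4aS,5S,8aS)-5-[(Ar1)methyl]-5,6,8a-trimethyl-3,4,4a,5,8,8a-hexahydronaphthalen-1(2H)-one
Product: 22 (4aS,5R,6S,8aS)-5-[(Ar2)methyl]-5,6,8a-trimethyloctahydronaphthalen-1(2H)-one, via phenol olefin 21 (not isolated)
Conditions: H2 (3 atm), Pd/C, EtOAc, 23 °C
Reagents that add atoms: none
Why: Heterogeneous hydrogenation should deliver hydrogen to the α face of the C7=C8 olefin, opposite the syn-axial methyls on C5 and C9, which sets C8 (H α, methyl equatorial); the same operation hydrogenolyses the aryl benzyl ether and unmasks the one phenol that is to be sulfated.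

**Step 12**
Reactants: 22 (4aS,5R,6S,8aS)-5-[(Ar2)methyl]-5,6,8a-trimethyloctahydronaphthalen-1(2H)-one
Product: 23 2-{[(1R,2S,4aS,8aS)-1,2,4a-trimethyl-5-methylidenedecahydronaphthalen-1-yl]methyl}-6-(TIPS-oxy)-4-[(TIPS-oxy)methyl]phenol
Conditions: Cp2TiMe2 (4 equiv), toluene–THF, 75 °C, dark; MeOH quench
Reagents that add atoms: dimethyltitanocene, [CH3-].[CH3-].[Ti+4].c1cc[cH-]c1.c1cc[cH-]c1
Why: Petasis methylenation (titanium methylidene) of the hindered C4 ketone; the non-basic reagent avoids the 1,2-silyl shift between the catechol oxygens that a phenoxide would invite, and no stereocentre is touched.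

**Step 13**
Reactants: 23 2-{[(1R,2S,4aS,8aS)-1,2,4a-trimethyl-5-methylidenedecahydronaphthalen-1-yl]methyl}-6-(TIPS-oxy)-4-[(TIPS-oxy)methyl]phenol
Product: 24 pyridinium 2-{[(1R,2S,4aS,8aS)-1,2,4a-trimethyl-5-methylidenedecahydronaphthalen-1-yl]methyl}-6-(TIPS-oxy)-4-[(TIPS-oxy)methyl]phenyl sulfate
Conditions: SO3·pyridine (5 equiv), pyridine, 50 °C
Reagents that add atoms: sulfur trioxide–pyridine, O=S(=O)([O-])[n+]1ccccc1
Why: O-sulfonation of the only free hydroxyl group; the second phenol and the benzylic alcohol are silylated and the exocyclic olefin is inert to the complexed SO3.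

**Step 14**
Reactants: 24 pyridinium 2-{[(1R,2S,4aS,8aS)-1,2,4a-trimethyl-5-methylidenedecahydronaphthalen-1-yl]methyl}-6-(TIPS-oxy)-4-[(TIPS-oxy)methyl]phenyl sulfate
Product: 26 2-hydroxy-4-(hydroxymethyl)-6-{[(1R,2S,4aS,8aS)-1,2,4a-trimethyl-5-methylidenedecahydronaphthalen-1-yl]methyl}phenyl hydrogen sulfate, via tetrabutylammonium sulfate 25 (not isolated)
Conditions: Bu4NF, THF, 0 → 23 °C; then sulfonic acid resin (H+ form), MeOH–H2O, 0 °C, freeze-drying
Reagents that add atoms: none
Why: Fluoride cleaves both Si–O bonds while the aryl sulfate monoester is inert to fluoride and base; brief cold proton exchange then gives the free acid without hydrolysis of the sulfate or migration of the exocyclic olefin.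

**Compound list**
1 | 3-bromo-4,5-dihydroxybenzaldehyde | O=Cc1cc(O)c(O)c(Br)c1 | starting material
2 | 4-(benzyloxy)-3-bromo-5-hydroxybenzaldehyde | O=Cc1cc(O)c(OCc2ccccc2)c(Br)c1 | intermediate
3 | [4-(benzyloxy)-3-bromo-5-hydroxyphenyl]methanol | OCc1cc(O)c(OCc2ccccc2)c(Br)c1 | intermediate
4 | {[4-(benzyloxy)-3-bromo-5-(TIPS-oxy)phenyl]methoxy}tri(propan-2-yl)silane | Brc1cc(CO[Si](C(C)C)(C(C)C)C(C)C)cc(O[Si](C(C)C)(C(C)C)C(C)C)c1OCc1ccccc1 | intermediate
5 | {2-(benzyloxy)-3-(TIPS-oxy)-5-[(TIPS-oxy)methyl]phenyl}lithium | [Li]c1cc(CO[Si](C(C)C)(C(C)C)C(C)C)cc(O[Si](C(C)C)(C(C)C)C(C)C)c1OCc1ccccc1 | intermediate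
6 | 2-(benzyloxy)-3-(TIPS-oxy)-5-[(TIPS-oxy)methyl]benzaldehyde | O=Cc1cc(CO[Si](C(C)C)(C(C)C)C(C)C)cc(O[Si](C(C)C)(C(C)C)C(C)C)c1OCc1ccccc1 | intermediate
7 | {2-(benzyloxy)-3-(TIPS-oxy)-5-[(TIPS-oxy)methyl]phenyl}methanol | OCc1cc(CO[Si](C(C)C)(C(C)C)C(C)C)cc(O[Si](C(C)C)(C(C)C)C(C)C)c1OCc1ccccc1 | intermediate
8 | 2-(benzyloxy)-3-(TIPS-oxy)-5-[(TIPS-oxy)methyl]benzyl bromide | BrCc1cc(CO[Si](C(C)C)(C(C)C)C(C)C)cc(O[Si](C(C)C)(C(C)C)C(C)C)c1OCc1ccccc1 | intermediate
9 | S-ethyl propanethioate | CCC(=O)SCC | starting material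
10 | lithium 1-(ethylsulfanyl)prop-1-en-1-olate | CC=C([O-])SCC.[Li+] | intermediate
11 | {[1-(ethylsulfanyl)prop-1-en-1-yl]oxy}trimethylsilane (E/Z mixture) | CC=C(SCC)O[Si](C)(C)C | intermediate
12 | 2-methylcyclohex-2-en-1-one | CC1=CCCCC1=O | starting material
13 | S-ethyl (2RS)-2-[(1S)-2-methyl-3-(trimethylsilyloxy)cyclohex-2-en-1-yl]propanethioate | C[Si](C)(C)OC1=C(C)[C@H](C(C)C(=O)SCC)CCC1 | intermediate
14 | lithium enolate of 13 | C[Si](C)(C)OC1=C(C)[C@H](C(C)=C([O-])SCC)CCC1.[Li+] | intermediate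
15 | S-ethyl (2S)-3-(Ar1)-2-methyl-2-[(1R)-2-methyl-3-(trimethylsilyloxy)cyclohex-2-en-1-yl]propanethioate | C[Si](C)(C)OC1=C(C)[C@H]([C@](C)(Cc2cc(CO[Si](C(C)C)(C(C)C)C(C)C)cc(O[Si](C(C)C)(C(C)C)C(C)C)c2OCc3ccccc3)C(=O)SCC)CCC1 | intermediate
16 | (3S)-4-(Ar1)-3-methyl-3-[(1R)-2-methyl-3-(trimethylsilyloxy)cyclohex-2-en-1-yl]butan-2-one | C[Si](C)(C)OC1=C(C)[C@H]([C@](C)(Cc2cc(CO[Si](C(C)C)(C(C)C)C(C)C)cc(O[Si](C(C)C)(C(C)C)C(C)C)c2OCc3ccccc3)C(C)=O)CCC1 | intermediate
17 | vinyltriphenylphosphonium bromide | C=C[P+](c1ccccc1)(c1ccccc1)c1ccccc1.[Br-] | starting material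
18 | tetrabutylammonium (3R)-3-[(2S)-1-(Ar1)-2-methyl-3-oxobutan-2-yl]-2-methylcyclohex-1-en-1-olate | [O-]C1=C(C)[C@H]([C@](C)(Cc2cc(CO[Si](C(C)C)(C(C)C)C(C)C)cc(O[Si](C(C)C)(C(C)C)C(C)C)c2OCc3ccccc3)C(C)=O)CCC1.CCCC[N+](CCCC)(CCCC)CCCC | intermediate
19 | (2S,3S)-3-[(2S)-1-(Ar1)-2-methyl-3-oxobutan-2-yl]-2-methyl-2-[2-(triphenyl-λ5-phosphanylidene)ethyl]cyclohexan-1-one | O=C1CCC[C@@H]([C@](C)(Cc2cc(CO[Si](C(C)C)(C(C)C)C(C)C)cc(O[Si](C(C)C)(C(C)C)C(C)C)c2OCc3ccccc3)C(C)=O)[C@]1(C)CC=P(c1ccccc1)(c1ccccc1)c1ccccc1 | intermediate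
20 | (4aS,5S,8aS)-5-[(Ar1)methyl]-5,6,8a-trimethyl-3,4,4a,5,8,8a-hexahydronaphthalen-1(2H)-one | O=C1CCC[C@H]2[C@](C)(Cc3cc(CO[Si](C(C)C)(C(C)C)C(C)C)cc(O[Si](C(C)C)(C(C)C)C(C)C)c3OCc4ccccc4)C(C)=CC[C@]12C | intermediate
21 | (4aS,5S,8aS)-5-[(Ar2)methyl]-5,6,8a-trimethyl-3,4,4a,5,8,8a-hexahydronaphthalen-1(2H)-one | O=C1CCC[C@H]2[C@](C)(Cc3cc(CO[Si](C(C)C)(C(C)C)C(C)C)cc(O[Si](C(C)C)(C(C)C)C(C)C)c3O)C(C)=CC[C@]12C | intermediate
22 | (4aS,5R,6S,8aS)-5-[(Ar2)methyl]-5,6,8a-trimethyloctahydronaphthalen-1(2H)-one | O=C1CCC[C@H]2[C@](C)(Cc3cc(CO[Si](C(C)C)(C(C)C)C(C)C)cc(O[Si](C(C)C)(C(C)C)C(C)C)c3O)[C@@H](C)CC[C@]12C | intermediate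
23 | 2-{[(1R,2S,4aS,8aS)-1,2,4a-trimethyl-5-methylidenedecahydronaphthalen-1-yl]methyl}-6-(TIPS-oxy)-4-[(TIPS-oxy)methyl]phenol | C=C1CCC[C@H]2[C@](C)(Cc3cc(CO[Si](C(C)C)(C(C)C)C(C)C)cc(O[Si](C(C)C)(C(C)C)C(C)C)c3O)[C@@H](C)CC[C@]12C | intermediate
24 | pyridinium 2-{[(1R,2S,4aS,8aS)-1,2,4a-trimethyl-5-methylidenedecahydronaphthalen-1-yl]methyl}-6-(TIPS-oxy)-4-[(TIPS-oxy)methyl]phenyl sulfate | C=C1CCC[C@H]2[C@](C)(Cc3cc(CO[Si](C(C)C)(C(C)C)C(C)C)cc(O[Si](C(C)C)(C(C)C)C(C)C)c3OS(=O)(=O)[O-])[C@@H](C)CC[C@]12C.c1cc[nH+]cc1 | intermediate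
25 | tetrabutylammonium 2-hydroxy-4-(hydroxymethyl)-6-{[(1R,2S,4aS,8aS)-1,2,4a-trimethyl-5-methylidenedecahydronaphthalen-1-yl]methyl}phenyl sulfate | C=C1CCC[C@H]2[C@](C)(Cc3cc(CO)cc(O)c3OS(=O)(=O)[O-])[C@@H](C)CC[C@]12C.CCCC[N+](CCCC)(CCCC)CCCC | intermediate
26 | 2-hydroxy-4-(hydroxymethyl)-6-{[(1R,2S,4aS,8aS)-1,2,4a-trimethyl-5-methylidenedecahydronaphthalen-1-yl]methyl}phenyl hydrogen sulfate | C=C1CCC[C@H]2[C@](C)(Cc3cc(CO)cc(O)c3OS(=O)(=O)O)[C@@H](C)CC[C@]12C | target

**Step count**
Total: 14 steps. Longest linear sequence: 12 steps (steps 1–5, then 8–14).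

**Steps most likely to fail, with fallbacks**

Step 10. Once the enolate is unmasked, proton transfer from the acetyl group to C5 (followed by bridged aldol closure onto C4) can compete with the Michael addition, and the hindered ylide may fail to close onto the neopentyl-type C8 ketone. The fallback sets out from 16 and comes back at 20; it makes the two bonds one after the other by enolate allylation and olefin metathesis. The C8 ketone of 16, the only carbonyl present, is methylenated with Cp2TiMe2 (toluene, 65 °C) to isopropenyl enol silane F1. MeLi (THF, 0 °C) then frees the regiodefined lithium enolate, which allyl bromide (−78 °C) alkylates anti to the C10 substituent to give allyl ketone F2. Ring-closing metathesis with the second-generation Grubbs catalyst (H2IMes)(PCy3)Cl2Ru=CHPh (toluene, 80 °C) closes ring B with loss of ethene and gives 20.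

Step 8. Facial discrimination at the enolate of 13 may be weak or reversed, and the hindered α-branched thioester enolate may alkylate slowly while it decays to a ketene. The fallback sets out from 8 and 12 and comes back at 15; it introduces the two C9 substituents in the opposite order, so whichever flank of the enolate proves the more shielded, one of the two orders delivers 15. Bromide 8 alkylates the lithium enolate of S-ethyl ethanethioate (LiN(iPr)2, THF, −78 °C) to give thioester F3. Silylation (LiN(iPr)2, Me3SiCl) gives ketene thioacetal F4. Mukaiyama–Michael addition of F4 to 12 under the conditions of step 7 gives enol silane F5, and enolisation (LiN(iPr)2) with methylation (MeI) gives 15. A weak bias in both orders would have to be met by separating the C9 epimers at 15.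

Step 7. The α-methyl enone may react sluggishly with the chiral Lewis acid, the face selectivity at C10 may be poor, and loss of the silyl group during isolation would erase the regiochemistry of the enolate. The fallback sets out from 12 and comes back at 13; it takes the absolute configuration from an enantioselective ketone reduction and a [3,3] chirality transfer. Corey–Bakshi–Shibata reduction of 12 (BH3·SMe2, the B-methyl oxazaborolidine enantiomer that gives the S alcohol) gives (1S)-2-methylcyclohex-2-en-1-ol F6. Johnson–Claisen rearrangement with triethyl orthopropanoate (propanoic acid cat., 140 °C) carries the C–O configuration suprafacially to C10 and gives ester F7. Me2AlSEt (from AlMe3 and ethanethiol, CH2Cl2) converts F7 into thioester F8. Hydroboration–oxidation (BH3·SMe2, 0 °C; NaBO3) places oxygen on C4 and gives alcohol F9, which Dess–Martin periodinane oxidises to ketone F10. Silylation under equilibrating conditions (Me3SiI, (Me3Si)2NH, CH2Cl2) gives the more substituted enol silane 13.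

**Further compounds**
F1 | step 10 | trimethyl({(3S)-3-[(2S)-1-(Ar1)-2,3-dimethylbut-3-en-2-yl]-2-methylcyclohex-1-en-1-yl}oxy)silane | C[Si](C)(C)OC1=C(C)[C@H]([C@](C)(Cc2cc(CO[Si](C(C)C)(C(C)C)C(C)C)cc(O[Si](C(C)C)(C(C)C)C(C)C)c2OCc3ccccc3)C(C)=C)CCC1
F2 | step 10 | (2S,3S)-3-[(2S)-1-(Ar1)-2,3-dimethylbut-3-en-2-yl]-2-methyl-2-(prop-2-en-1-yl)cyclohexan-1-one | O=C1CCC[C@@H]([C@](C)(Cc2cc(CO[Si](C(C)C)(C(C)C)C(C)C)cc(O[Si](C(C)C)(C(C)C)C(C)C)c2OCc3ccccc3)C(C)=C)[C@]1(C)CC=C
F3 | step 8 | S-ethyl 3-(Ar1)propanethioate | CCSC(=O)CCc1cc(CO[Si](C(C)C)(C(C)C)C(C)C)cc(O[Si](C(C)C)(C(C)C)C(C)C)c1OCc1ccccc1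
F4 | step 8 | {[3-(Ar1)-1-(ethylsulfanyl)prop-1-en-1-yl]oxy}trimethylsilane | CCSC(O[Si](C)(C)C)=CCc1cc(CO[Si](C(C)C)(C(C)C)C(C)C)cc(O[Si](C(C)C)(C(C)C)C(C)C)c1OCc1ccccc1
F5 | step 8 | S-ethyl (2RS)-3-(Ar1)-2-[(1S)-2-methyl-3-(trimethylsilyloxy)cyclohex-2-en-1-yl]propanethioate | C[Si](C)(C)OC1=C(C)[C@H](C(Cc2cc(CO[Si](C(C)C)(C(C)C)C(C)C)cc(O[Si](C(C)C)(C(C)C)C(C)C)c2OCc3ccccc3)C(=O)SCC)CCC1
F6 | step 7 | (1S)-2-methylcyclohex-2-en-1-ol | O[C@H]1CCCC=C1C
F7 | step 7 | ethyl (2RS)-2-[(1S)-2-methylcyclohex-2-en-1-yl]propanoate | CCOC(=O)C(C)[C@@H]1CCCC=C1C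
F8 | step 7 | S-ethyl (2RS)-2-[(1S)-2-methylcyclohex-2-en-1-yl]propanethioate | CCSC(=O)C(C)[C@@H]1CCCC=C1C
F9 | step 7 | S-ethyl 2-[(1R)-3-hydroxy-2-methylcyclohexyl]propanethioate (mixture at the other centres) | CCSC(=O)C(C)[C@@H]1CCCC(O)C1C
F10 | step 7 | S-ethyl 2-[(1R)-2-methyl-3-oxocyclohexyl]propanethioate (mixture at the other centres) | CCSC(=O)C(C)[C@@H]1CCCC(=O)C1C
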